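**Retrosynthetic overview**

1. The target is one carbocycle, the enol form of a 2-benzoylcyclohexane-1,3,5-trione. Ring labels: C1 (one prenyl), C2 (O), C3 (quaternary, two prenyls), C4 (O), C5 (benzoyl, carbonyl carbon C7), C6 (O). The strategy rests on the quaternary C3, which in an open chain C4–C3–C2–C1 leaves C1 as the only acidic carbon, and on C5–C6 with C7 being acetophenone extended by one carbon at the carboxyl level.
2. Last disconnection: C6–OH back to C6–SMe, a vinylogous thioester that is hydrolysed at the end.
3. Key disconnection: C1–C6 and C4–C5. This gives a fully prenylated β-keto ester (C1 to C4) and 3,3-bis(methylsulfanyl)-1-phenylprop-2-en-1-one (C5, C6, C7). The only ring of the molecule is closed here, in one flask.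
4. The keto ester comes from methyl acetoacetate and prenyl bromide (γ-alkylation of the dianion, then double α-alkylation); the dithioacetal comes from acetophenone, CS2 and MeI.

Key step: step 4

Remark: the target has no stereocentre and is a set of rapidly equilibrating enol tautomers, of which the one in the given SMILES is drawn for 13; enolates and enol tautomers are treated as forms of the numbered compound they derive from, and only species with a new connectivity of heavy atoms get their own number.

**Route**

Step 1
Reactants: 1 methyl acetoacetate; 2 1-bromo-3-methylbut-2-ene (prenyl bromide)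
Product: 3 methyl 7-methyl-3-oxooct-6-enoate
Conditions: NaH (1.1 equiv), THF, 0 °C; n-BuLi (1.05 equiv), 0 °C; 2 (1.0 equiv), 0 °C to rt; cold 1 M HCl
Reagents that add atoms: none
Why: Weiler dianion alkylation, in which the terminal carbanion of the sodium lithium dianion is far more nucleophilic than the stabilised central enolate and takes the allylic bromide by SN2 at the former methyl carbon only, with no stereocentre formed.

Step 2
Reactants: 3 methyl 7-methyl-3-oxooct-6-enoate; 2 1-bromo-3-methylbut-2-ene (2.3 equiv in all)
Product: 5 methyl 7-methyl-2,2-bis(3-methylbut-2-enyl)-3-oxooct-6-enoate, via monoprenylated keto ester 4 (not isolated)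
Conditions: NaH (1.1 equiv), THF, 0 °C, 2 (1.1 equiv), rt; then NaH (1.2 equiv), 2 (1.2 equiv), rt to 45 °C; aq NH4Cl
Reagents that add atoms: none
Why: Acetoacetic ester alkylation run twice, in which the tightly paired sodium enolate in THF should react with the soft allylic bromide at carbon, first to 4 and after a second deprotonation to the quaternary carbon, which carries two identical prenyl groups and is therefore not a stereocentre.

Step 3
Reactants: 6 acetophenone; 7 carbon disulfide
Product: 10 3,3-bis(methylsulfanyl)-1-phenylprop-2-en-1-one, via disodium ene-dithiolate 8 (not isolated), via sodium S-methyl dithioate 9 (not isolated)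
Conditions: NaH (2.2 equiv), THF/DMF, 0 °C; CS2 (1.1 equiv), 0 °C to rt; MeI (2.3 equiv), 0 °C to rt
Reagents that add atoms: iodomethane, CI
Why: Standard preparation of an α-oxo ketene dithioacetal, in which the sodium enolate of acetophenone adds to carbon disulfide, the dithioate is deprotonated again to the ene-1,1-dithiolate 8, and the two soft sulfur atoms are methylated one after the other by SN2.

Step 4
Reactants: 5 methyl 7-methyl-2,2-bis(3-methylbut-2-enyl)-3-oxooct-6-enoate; 10 3,3-bis(methylsulfanyl)-1-phenylprop-2-en-1-one
Product: 12 4-benzoyl-5-hydroxy-3-(methylsulfanyl)-2,6,6-tris(3-methylbut-2-enyl)cyclohexa-2,4-dien-1-one, via open-chain enedione ester 11 (not isolated)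
Conditions: KN(SiMe3)2 (2.3 equiv), THF, −78 °C, then 5; 10 (1.05 equiv), −78 °C to rt; then 60 °C; cold 1 M HCl to pH 3–4
Reagents that add atoms: none
Why: Proposed new method: the potassium enolate of 5, which can form only at C1 because C3 is quaternary, should add in conjugate fashion to the bis(methylsulfanyl) carbon C6 of 10 and expel methanethiolate (C1–C6 bond, intermediate 11); the closest known reaction type is the addition–elimination of potassium ketone enolates to α-oxo ketene dithioacetals (Junjappa–Ila chemistry), extended here by a Claisen ring closure in the same flask. The second equivalent of base removes the now doubly activated C1–H of 11, and the resulting pentadienyl-type enolate (O–C2–C1–C6–C5–C7–O) should be acylated at C5, its α-carbon with respect to the benzoyl group, by the methyl ester carbon C4 in a 6-exo-trig Dieckmann-type closure (C4–C5 bond), in the way polyketo ester anions cyclise to acylphloroglucinols. Loss of methoxide and deprotonation of the very acidic C5–H of the cyclic product drain the equilibria and protect the ring from retro-Claisen cleavage. No stereocentre is created, since C3 bears two identical prenyl groups and every other ring carbon is trigonal. The step needs conjugate attack at C6 instead of carbonyl attack at C7, and ring closure C5 to C4 instead of an aldol closure. Potassium as counter-ion keeps carbonyl addition reversible so that the addition–elimination wins, the quaternary C3 removes every proton an aromatising aldol condensation would need, and closure through C1 or through the benzoyl oxygen would give a four- or an eight-membered ring.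

Step 5
Reactants: 12 4-benzoyl-5-hydroxy-3-(methylsulfanyl)-2,6,6-tris(3-methylbut-2-enyl)cyclohexa-2,4-dien-1-one
Product: 13 2-benzoyl-3,5-dihydroxy-4,4,6-tris(3-methylbut-2-enyl)cyclohexa-2,5-dien-1-one (target)
Conditions: LiOH·H2O (10 equiv), THF/H2O 1:1, degassed, argon, 60 °C; then 1 M HCl to pH 2–3, 0 °C
Reagents that add atoms: lithium hydroxide, [Li+].[OH-]
Why: Vinylogous thioester saponification by addition–elimination, in which hydroxide adds to C6 (the β-carbon of the C2=O/C1=C6 enone), methanethiolate leaves and the product is held as its delocalised lithium enolate until cold acidification, while the prenyl alkenes are inert to aqueous base, exclusion of air should prevent autoxidation of the enolate, and no stereocentre is involved.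

**Compound list**

1 | methyl acetoacetate (methyl 3-oxobutanoate) | COC(=O)CC(C)=O | starting material
2 | 1-bromo-3-methylbut-2-ene (prenyl bromide) | CC(C)=CCBr | starting material
3 | methyl 7-methyl-3-oxooct-6-enoate | COC(=O)CC(=O)CCC=C(C)C | intermediate
4 | methyl 7-methyl-2-(3-methylbut-2-enyl)-3-oxooct-6-enoate (racemic) | COC(=O)C(CC=C(C)C)C(=O)CCC=C(C)C | intermediate
5 | methyl 7-methyl-2,2-bis(3-methylbut-2-enyl)-3-oxooct-6-enoate | COC(=O)C(CC=C(C)C)(CC=C(C)C)C(=O)CCC=C(C)C | intermediate
6 | acetophenone | CC(=O)c1ccccc1 | starting material
7 | carbon disulfide | S=C=S | starting material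
8 | disodium 3-oxo-3-phenylprop-1-ene-1,1-bis(thiolate) | [Na+].[Na+].[S-]C([S-])=CC(=O)c1ccccc1 | intermediate
9 | sodium 1-(methylsulfanyl)-3-oxo-3-phenylprop-1-ene-1-thiolate (alkene geometry not defined) | [Na+].CSC([S-])=CC(=O)c1ccccc1 | intermediate
10 | 3,3-bis(methylsulfanyl)-1-phenylprop-2-en-1-one | CSC(SC)=CC(=O)c1ccccc1 | intermediate
11 | methyl 7-methyl-2,2-bis(3-methylbut-2-enyl)-4-[1-(methylsulfanyl)-3-oxo-3-phenylprop-1-enyl]-3-oxooct-6-enoate (racemic, alkene geometry not defined) | COC(=O)C(CC=C(C)C)(CC=C(C)C)C(=O)C(CC=C(C)C)C(SC)=CC(=O)c1ccccc1 | intermediate
12 | 4-benzoyl-5-hydroxy-3-(methylsulfanyl)-2,6,6-tris(3-methylbut-2-enyl)cyclohexa-2,4-dien-1-one | CSC1=C(CC=C(C)C)C(=O)C(CC=C(C)C)(CC=C(C)C)C(O)=C1C(=O)c1ccccc1 | intermediate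
13 | 2-benzoyl-3,5-dihydroxy-4,4,6-tris(3-methylbut-2-enyl)cyclohexa-2,5-dien-1-one | CC(C)=CCC1=C(O)C(CC=C(C)C)(CC=C(C)C)C(O)=C(C(=O)c2ccccc2)C1=O | target

**Step count and risks**

Total step count: 5. Longest linear sequence: 4 steps (steps 1, 2, 4, 5).

Steps most likely to fail:

Step 4. The enolate may add to the carbonyl group of 10 instead of its β-carbon. The sequence may also stall at the stabilised open-chain enolate, because ring closure onto the hindered ester next to the quaternary carbon is slow. The fallback is the known dearomatising C-alkylation of acylphloroglucinols. It sets out from prenyl bromide 2 (3.0–3.3 equiv), which is reacted with commercially available 2,4,6-trihydroxybenzophenone F1 and NaOMe in MeOH at −10 to 0 °C. The first two prenyl groups should enter the two free ring positions and the third should enter one of them again to give the geminal pair. After acidification and chromatographic removal of under-, over- and O-alkylated material, the fallback comes back to the route at 13.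

Step 5. Attack of hydroxide at C6 may be too slow because the substrate is an electron-rich enolate under the conditions, and prolonged heating in base could cause retro-Claisen loss of the benzoyl group. The fallback replaces hydroxide by an oximate as a more nucleophilic oxygen donor. It sets out from 12, which is treated with (E)-benzaldehyde oxime (3 equiv) and Cs2CO3 in DMSO at 70 °C. Addition–elimination at C6 should give 4-benzoyl-3-[(benzylideneamino)oxy]-5-hydroxy-2,6,6-tris(3-methylbut-2-enyl)cyclohexa-2,4-dien-1-one F2, which in the same basic medium should fragment to benzonitrile and the C6 enolate. Cold acidification brings the fallback back to the route at 13.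

Step 2. O-alkylation of the hindered monoprenyl enolate may compete in the second alkylation, or the second alkylation may stay incomplete. The fallback is a Tsuji–Trost allylation. Methyl 3-methylbut-2-enyl carbonate F3 is first made from 3-methylbut-2-en-1-ol, methyl chloroformate and pyridine in CH2Cl2 at 0 °C. The fallback then sets out from 3, which is heated with F3 (2.4 equiv) and Pd(PPh3)4 (5 mol %, zerovalent palladium) in THF at 50 °C. The methoxide set free from the carbonate serves as base, and the soft enolate should attack the unsubstituted terminus of the π-prenyl palladium complex at carbon only. The reaction passes through 4 and comes back to the route at 5.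

**Further compounds**

F1 | step 4 | 2,4,6-trihydroxybenzophenone | O=C(c1ccccc1)c1c(O)cc(O)cc1O
F2 | step 5 | 4-benzoyl-3-[(benzylideneamino)oxy]-5-hydroxy-2,6,6-tris(3-methylbut-2-enyl)cyclohexa-2,4-dien-1-one | CC(C)=CCC1=C(O/N=C/c2ccccc2)C(C(=O)c2ccccc2)=C(O)C(CC=C(C)C)(CC=C(C)C)C1=O
F3 | step 2 | methyl 3-methylbut-2-enyl carbonate | COC(=O)OCC=C(C)C
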